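**Retrosynthetic overview**
- Target ⇐ fully protected flavone, by removal of the 3-O-MOM group and then of the 7-O-TIPS and 2''-O-TBS groups.
- Feature used: ring C (O1, C2-aryl, C3-OH, C4=O) is the 3-hydroxy-4-pyranone of kojic acid, and ring A has oxygen at C5 and C7, hydrogen at C6 and the chain at C8. This is the pattern given by a ketene carbonyl carbon (C5), the CH and C–OSi carbons of a siloxyalkyne (C6, C7) and a substituted diazo carbon (C8).
- Key disconnection of ring A: C8–C8a (Wolff shift), C5–C6 and C7–C8 (ketene plus HC≡C–OTIPS), C4a–C5 (six-electron closure) ⇒ pyranonyl α-diazo ketone and (triisopropylsilyloxy)acetylene.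
- Diazo ketone ⇐ ketone (detrifluoroacetylative diazo transfer) ⇐ pyranone-2-carbaldehyde plus chain Grignard reagent. The aldehyde comes from kojic acid (bromination, MOM, Suzuki coupling, oxidation), the chain with its (S)-centre from (S)-α-hydroxy-γ-butyrolactone, the alkyne from 3-phenylisoxazole.
- Ring order: ring C is bought, ring B is attached by Suzuki coupling, ring A is closed last.

Key step: step 13

Assumption: (triisopropylsilyloxy)acetylene is treated as not purchasable and is made in step 12; flavone numbering (C4a, C5–C8, C8a, side chain C1''–C4'') is used for ring A.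

**Route**

Step 1
Reactants: 1 kojic acid (5-hydroxy-2-(hydroxymethyl)-4H-pyran-4-one)
Product: 2 6-bromokojic acid (2-bromo-3-hydroxy-6-(hydroxymethyl)-4H-pyran-4-one)
Conditions: NBS (1.05 equiv), MeCN, 0 °C to rt
Reagents that add atoms: N-bromosuccinimide, O=C1CCC(=O)N1Br
Why: Electrophilic bromination (SEAr type) of the enolic 3-hydroxy-4-pyranone takes place at C6, the only free carbon ortho to the 5-OH, as is established for kojic acid.

Step 2
Reactants: 2 6-bromokojic acid
Product: 3 2-bromo-6-(hydroxymethyl)-3-(methoxymethoxy)-4H-pyran-4-one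
Conditions: MOMCl (1.05 equiv), K2CO3, acetone, 0 °C to rt
Reagents that add atoms: chloromethyl methyl ether, COCCl
Why: Williamson-type O-alkylation in which carbonate deprotonates only the acidic enolic OH (pKa about 8), so one equivalent of MOMCl caps this oxygen, the later 3-OH of the flavonol, and leaves the primary alcohol free for step 4.

Step 3
Reactants: 3 2-bromo-6-(hydroxymethyl)-3-(methoxymethoxy)-4H-pyran-4-one; 4 4-methoxyphenylboronic acid
Product: 5 6-(hydroxymethyl)-3-(methoxymethoxy)-2-(4-methoxyphenyl)-4H-pyran-4-one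
Conditions: Pd(PPh3)4 (5 mol%), K2CO3, 1,4-dioxane/H2O (5:1), 80 °C
Reagents that add atoms: none
Why: Suzuki–Miyaura coupling in which the 2-bromo-4-pyranone, a vinylogous acyl bromide, adds readily to zerovalent palladium, while the mild carbonate base leaves the MOM ether, the pyranone and the free alcohol intact; this attaches ring B.

Step 4
Reactants: 5 6-(hydroxymethyl)-3-(methoxymethoxy)-2-(4-methoxyphenyl)-4H-pyran-4-one
Product: 6 5-(methoxymethoxy)-6-(4-methoxyphenyl)-4-oxo-4H-pyran-2-carbaldehyde
Conditions: MnO2 (activated, excess), CH2Cl2, rt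
Reagents that add atoms: none
Why: MnO2 oxidises the allylic-type hydroxymethyl group on the pyranone to the aldehyde under neutral conditions and stops there, as is known for O-protected kojic acids.

Step 5
Reactants: 7 (S)-α-hydroxy-γ-butyrolactone ((3S)-3-hydroxyoxolan-2-one)
Product: 8 (3S)-3-(tert-butyldimethylsilyloxy)oxolan-2-one
Conditions: TBSCl, imidazole, DMF, rt
Reagents that add atoms: tert-butyldimethylsilyl chloride, CC(C)(C)[Si](C)(C)Cl
Why: Standard silylation of the secondary alcohol; the (S)-centre of the chiral pool, which becomes C2'' of the target, is not a reacting centre in this or any later step.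

Step 6
Reactants: 8 (3S)-3-(tert-butyldimethylsilyloxy)oxolan-2-one
Product: 9 (3S)-3-(tert-butyldimethylsilyloxy)-5-hydroxypentan-2-one (in equilibrium with its cyclic hemiketal)
Conditions: MeLi (1.05 equiv), THF, −78 °C; AcOH quench at −78 °C
Reagents that add atoms: methyllithium, [Li]C
Why: Mono-addition of MeLi to a γ-lactone, in which the lithium hemiketal alkoxide is stable at −78 °C and gives the methyl ketone only on the cold acidic quench, so a second addition is avoided and the α-stereocentre is never exposed to an equilibrating base.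

Step 7
Reactants: 9 (3S)-3-(tert-butyldimethylsilyloxy)-5-hydroxypentan-2-one
Product: 10 (3S)-3-(tert-butyldimethylsilyloxy)-4-methylpent-4-en-1-ol
Conditions: Ph3PCH3Br, n-BuLi (3 equiv of ylide), THF, 0 °C
Reagents that add atoms: methyltriphenylphosphonium bromide, C[P+](c1ccccc1)(c1ccccc1)c1ccccc1.[Br-]
Why: Wittig methylenation of the open-chain methyl ketone with the non-stabilised ylide (one extra equivalent is spent on the OH); at 0 °C with a lithium counter-ion, olefination should be faster than enolisation of the α-siloxy ketone and than silyl migration to the primary alkoxide.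

Step 8
Reactants: 10 (3S)-3-(tert-butyldimethylsilyloxy)-4-methylpent-4-en-1-ol
Product: 11 (3S)-5-bromo-3-(tert-butyldimethylsilyloxy)-2-methylpent-1-ene
Conditions: CBr4, PPh3, CH2Cl2, 0 °C
Reagents that add atoms: carbon tetrabromide, BrC(Br)(Br)Br
Why: Appel bromination converts the primary alcohol by SN2 at CH2 under neutral conditions, which the allylic silyl ether, the alkene and the stereocentre tolerate.

Step 9
Reactants: 11 (3S)-5-bromo-3-(tert-butyldimethylsilyloxy)-2-methylpent-1-ene; 6 5-(methoxymethoxy)-6-(4-methoxyphenyl)-4-oxo-4H-pyran-2-carbaldehyde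
Product: 13 2-[(4S)-4-(tert-butyldimethylsilyloxy)-1-hydroxy-5-methylhex-5-enyl]-5-(methoxymethoxy)-6-(4-methoxyphenyl)-4H-pyran-4-one (both carbinol epimers), via Grignard reagent 12 (not isolated)
Conditions: 11, Mg turnings, THF, 40 °C; then added to 6, THF, −78 °C; then H2O
Reagents that add atoms: none
Why: Grignard formation from the primary bromide (a γ-siloxy alkylmagnesium halide cannot β-eliminate) and 1,2-addition to the aldehyde, which at −78 °C is far more electrophilic than the vinylogous-ester carbonyl C4 of the pyranone; the new carbinol centre forms without control and is erased in step 10.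

Step 10
Reactants: 13 2-[(4S)-4-(tert-butyldimethylsilyloxy)-1-hydroxy-5-methylhex-5-enyl]-5-(methoxymethoxy)-6-(4-methoxyphenyl)-4H-pyran-4-one
Product: 14 2-[(4S)-4-(tert-butyldimethylsilyloxy)-5-methylhex-5-enoyl]-5-(methoxymethoxy)-6-(4-methoxyphenyl)-4H-pyran-4-one
Conditions: Dess–Martin periodinane, CH2Cl2, 0 °C to rt
Reagents that add atoms: none
Why: Dess–Martin oxidation of the secondary heteroaryl carbinol gives the ketone under mild conditions that MOM, TBS and the alkene survive.

Step 11
Reactants: 14 2-[(4S)-4-(tert-butyldimethylsilyloxy)-5-methylhex-5-enoyl]-5-(methoxymethoxy)-6-(4-methoxyphenyl)-4H-pyran-4-one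
Product: 17 2-[(4S)-2-diazo-4-(tert-butyldimethylsilyloxy)-5-methylhex-5-enoyl]-5-(methoxymethoxy)-6-(4-methoxyphenyl)-4H-pyran-4-one, via lithium enolate 15 (not isolated), via trifluoroacetyl ketone 16 (not isolated)
Conditions: LiN(SiMe3)2, THF, −78 °C; CF3CO2CH2CF3, −78 °C; cold 5% aq. HCl work-up; then MsN3, Et3N, H2O (1 equiv), MeCN, rt
Reagents that add atoms: methanesulfonyl azide, CS(=O)(=O)N=[N+]=[N-]
Why: Danheiser detrifluoroacetylative diazo transfer, in which the enolate at the only enolisable position is C-trifluoroacetylated and the resulting 1,3-dicarbonyl takes up the diazo group from MsN3 with loss of the trifluoroacetyl group as the N-acylsulfonamide, the standard route to α-diazo ketones that carry an α-alkyl group.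

Step 12
Reactants: 18 3-phenylisoxazole
Product: 20 (triisopropylsilyloxy)acetylene, via lithium ethynolate 19 (not isolated)
Conditions: LiN(i-Pr)2, THF, −78 °C; then TIPSOTf, −78 °C to 0 °C
Reagents that add atoms: triisopropylsilyl trifluoromethanesulfonate, CC(C)[Si](C(C)C)(C(C)C)OS(=O)(=O)C(F)(F)F
Why: Base-induced fragmentation of a 5-unsubstituted isoxazole (removal of H5 triggers cycloreversion to benzonitrile and the ynolate, the Schöllkopf–Hoppe ynolate generation) followed by O-silylation of the ynolate with the hard, bulky silyl triflate, the Kowalski–Kozmin way to triisopropylsilyl ynol ethers; the bulky silyl group disfavours C-silylation to the silylketene.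

Step 13
Reactants: 17 2-[(4S)-2-diazo-4-(tert-butyldimethylsilyloxy)-5-methylhex-5-enoyl]-5-(methoxymethoxy)-6-(4-methoxyphenyl)-4H-pyran-4-one; 20 (triisopropylsilyloxy)acetylene
Product: 25 5-hydroxy-3-(methoxymethoxy)-4'-methoxy-7-(triisopropylsilyloxy)-8-[(2S)-2-(tert-butyldimethylsilyloxy)-3-methylbut-3-enyl]flavone, via pyranonyl ketene 21 (not isolated), via cyclobutenone 22 (not isolated), via dienylketene 23 (not isolated), via cyclohexadienone 24 (not isolated)
Conditions: hν (medium-pressure Hg lamp, uranium-glass filter, >340 nm), 20 (3 equiv), degassed ClCH2CH2Cl, 20 °C; then 80 °C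
Reagents that add atoms: none
Why: Light expels N2 from 17 and the pyranonyl group shifts from the carbonyl carbon to the diazo carbon (photochemical Wolff rearrangement, forming C8–C8a) to give ketene 21; the electron-rich siloxyalkyne adds across its C=C in a [2+2] cycloaddition (C5–C6 and C7–C8) to give cyclobutenone 22, which opens reversibly by four-electron electrocyclic cleavage to dienylketene 23. Ring A closes by thermal disrotatory six-electron electrocyclisation of the isomer of 23 that has the ketenyl group cis to the pyranone, onto the C2=C3 bond of the pyranone (forming C4a–C5), and the resulting dienone 24, whose C4a–H lies between two carbonyl groups, enolises at once to the aromatic 5-phenol 25. The reaction type is the photochemical Danheiser benzannulation of vinyl, aryl and heteroaryl α-diazo ketones with siloxyalkynes (irradiation, then warming to 80 °C), applied here to a pyranone-based unsaturated diazo ketone. No stereocentre is created: the quaternary carbon of 22 and the sp3 C4a of 24 vanish on the way to the arene, and the (S)-carbinol two bonds from the reacting carbon is not touched. The step needs the Wolff shift to outrun the 1,2-hydrogen shift of the carbene, which direct long-wavelength irradiation of the diazo chromophore without sensitiser favours, and it needs the siloxy carbon to end next to C8, which the polarity of the ynol ether secures because its unsubstituted nucleophilic carbon bonds to the ketene carbonyl carbon. The three oxygens of ring A emerge differentiated (free chelated 5-OH, 7-O-TIPS, ring oxygen O1), so no 6- versus 8-isomer can form.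

Step 14
Reactants: 25 5-hydroxy-3-(methoxymethoxy)-4'-methoxy-7-(triisopropylsilyloxy)-8-[(2S)-2-(tert-butyldimethylsilyloxy)-3-methylbut-3-enyl]flavone
Product: 26 3,5-dihydroxy-4'-methoxy-7-(triisopropylsilyloxy)-8-[(2S)-2-(tert-butyldimethylsilyloxy)-3-methylbut-3-enyl]flavone
Conditions: MgBr2·OEt2, n-BuSH, Et2O/CH2Cl2, 0 °C to rt
Reagents that add atoms: none
Why: Chelation-assisted acetal cleavage in which MgBr2 binds the 3-O-MOM oxygen together with the C4 carbonyl and the thiol takes up the methoxymethyl group, conditions under which silyl ethers, the alkene and the aryl methyl ether are inert; at this stage O7 and O2'' are still silylated, so no free 7-OH or allylic alcohol is exposed to a Lewis acid.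

Step 15
Reactants: 26 3,5-dihydroxy-4'-methoxy-7-(triisopropylsilyloxy)-8-[(2S)-2-(tert-butyldimethylsilyloxy)-3-methylbut-3-enyl]flavone
Product: 27 2''-hydroxy-3''-en-anhydroicaritin (3,5,7-trihydroxy-8-[(2S)-2-hydroxy-3-methylbut-3-enyl]-4'-methoxyflavone)
Conditions: Bu4NF, AcOH (1:1, 4 equiv), THF, 0 °C to rt, argon
Reagents that add atoms: none
Why: Fluoride-mediated desilylation cleaves the aryl TIPS ether and the secondary TBS ether in one operation; buffering with AcOH keeps the polyphenolic flavonol from base-promoted oxidation and the (S)-carbinol is not touched.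

**Compound list**

1 | kojic acid (5-hydroxy-2-(hydroxymethyl)-4H-pyran-4-one) | OCc1cc(=O)c(O)co1 | starting material
2 | 6-bromokojic acid (2-bromo-3-hydroxy-6-(hydroxymethyl)-4H-pyran-4-one) | OCc1cc(=O)c(O)c(Br)o1 | intermediate
3 | 2-bromo-6-(hydroxymethyl)-3-(methoxymethoxy)-4H-pyran-4-one | OCc1cc(=O)c(OCOC)c(Br)o1 | intermediate
4 | 4-methoxyphenylboronic acid | COc1ccc(B(O)O)cc1 | starting material
5 | 6-(hydroxymethyl)-3-(methoxymethoxy)-2-(4-methoxyphenyl)-4H-pyran-4-one | OCc1cc(=O)c(OCOC)c(-c2ccc(OC)cc2)o1 | intermediate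
6 | 5-(methoxymethoxy)-6-(4-methoxyphenyl)-4-oxo-4H-pyran-2-carbaldehyde | O=Cc1cc(=O)c(OCOC)c(-c2ccc(OC)cc2)o1 | intermediate
7 | (S)-α-hydroxy-γ-butyrolactone ((3S)-3-hydroxyoxolan-2-one) | O=C1OCC[C@@H]1O | starting material
8 | (3S)-3-(tert-butyldimethylsilyloxy)oxolan-2-one | O=C1OCC[C@@H]1O[Si](C)(C)C(C)(C)C | intermediate
9 | (3S)-3-(tert-butyldimethylsilyloxy)-5-hydroxypentan-2-one | CC(=O)[C@@H](O[Si](C)(C)C(C)(C)C)CCO | intermediate
10 | (3S)-3-(tert-butyldimethylsilyloxy)-4-methylpent-4-en-1-ol | C=C(C)[C@@H](O[Si](C)(C)C(C)(C)C)CCO | intermediate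
11 | (3S)-5-bromo-3-(tert-butyldimethylsilyloxy)-2-methylpent-1-ene | C=C(C)[C@@H](O[Si](C)(C)C(C)(C)C)CCBr | intermediate
12 | [(3S)-3-(tert-butyldimethylsilyloxy)-4-methylpent-4-enyl]magnesium bromide | C=C(C)[C@@H](O[Si](C)(C)C(C)(C)C)CC[Mg]Br | intermediate
13 | 2-[(4S)-4-(tert-butyldimethylsilyloxy)-1-hydroxy-5-methylhex-5-enyl]-5-(methoxymethoxy)-6-(4-methoxyphenyl)-4H-pyran-4-one (both carbinol epimers) | C=C(C)[C@@H](O[Si](C)(C)C(C)(C)C)CCC(O)c1cc(=O)c(OCOC)c(-c2ccc(OC)cc2)o1 | intermediate
14 | 2-[(4S)-4-(tert-butyldimethylsilyloxy)-5-methylhex-5-enoyl]-5-(methoxymethoxy)-6-(4-methoxyphenyl)-4H-pyran-4-one | C=C(C)[C@@H](O[Si](C)(C)C(C)(C)C)CCC(=O)c1cc(=O)c(OCOC)c(-c2ccc(OC)cc2)o1 | intermediate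
15 | lithium enolate of 14 (enolate at C1=C2 of the acyl chain) | C=C(C)[C@@H](O[Si](C)(C)C(C)(C)C)CC=C(O[Li])c1cc(=O)c(OCOC)c(-c2ccc(OC)cc2)o1 | intermediate
16 | 2-[(4S)-4-(tert-butyldimethylsilyloxy)-5-methyl-2-(trifluoroacetyl)hex-5-enoyl]-5-(methoxymethoxy)-6-(4-methoxyphenyl)-4H-pyran-4-one (both C2 epimers) | C=C(C)[C@@H](O[Si](C)(C)C(C)(C)C)CC(C(=O)C(F)(F)F)C(=O)c1cc(=O)c(OCOC)c(-c2ccc(OC)cc2)o1 | intermediate
17 | 2-[(4S)-2-diazo-4-(tert-butyldimethylsilyloxy)-5-methylhex-5-enoyl]-5-(methoxymethoxy)-6-(4-methoxyphenyl)-4H-pyran-4-one | C=C(C)[C@@H](O[Si](C)(C)C(C)(C)C)CC(=[N+]=[N-])C(=O)c1cc(=O)c(OCOC)c(-c2ccc(OC)cc2)o1 | intermediate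
18 | 3-phenylisoxazole | c1ccc(-c2ccon2)cc1 | starting material
19 | lithium ethynolate | [Li]OC#C | intermediate
20 | (triisopropylsilyloxy)acetylene | C#CO[Si](C(C)C)(C(C)C)C(C)C | intermediate
21 | (4S)-4-(tert-butyldimethylsilyloxy)-2-[5-(methoxymethoxy)-6-(4-methoxyphenyl)-4-oxo-4H-pyran-2-yl]-5-methylhexa-1,5-dien-1-one (ketene) | C=C(C)[C@@H](O[Si](C)(C)C(C)(C)C)CC(=C=O)c1cc(=O)c(OCOC)c(-c2ccc(OC)cc2)o1 | intermediate
22 | 4-[(2S)-2-(tert-butyldimethylsilyloxy)-3-methylbut-3-enyl]-4-[5-(methoxymethoxy)-6-(4-methoxyphenyl)-4-oxo-4H-pyran-2-yl]-3-(triisopropylsilyloxy)cyclobut-2-en-1-one (both C4 epimers) | C=C(C)[C@@H](O[Si](C)(C)C(C)(C)C)CC1(c2cc(=O)c(OCOC)c(-c3ccc(OC)cc3)o2)C(=O)C=C1O[Si](C(C)C)(C(C)C)C(C)C | intermediate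
23 | (3E,6S)-6-(tert-butyldimethylsilyloxy)-4-[5-(methoxymethoxy)-6-(4-methoxyphenyl)-4-oxo-4H-pyran-2-yl]-7-methyl-3-(triisopropylsilyloxy)octa-1,3,7-trien-1-one (dienylketene, ketenyl cis to the pyranone) | C=C(C)[C@@H](O[Si](C)(C)C(C)(C)C)C/C(c1cc(=O)c(OCOC)c(-c2ccc(OC)cc2)o1)=C(/C=C=O)O[Si](C(C)C)(C(C)C)C(C)C | intermediate
24 | 8-[(2S)-2-(tert-butyldimethylsilyloxy)-3-methylbut-3-enyl]-3-(methoxymethoxy)-2-(4-methoxyphenyl)-7-(triisopropylsilyloxy)-4aH-chromene-4,5-dione (both C4a epimers) | C=C(C)[C@@H](O[Si](C)(C)C(C)(C)C)CC1=C2OC(-c3ccc(OC)cc3)=C(OCOC)C(=O)C2C(=O)C=C1O[Si](C(C)C)(C(C)C)C(C)C | intermediate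
25 | 5-hydroxy-3-(methoxymethoxy)-4'-methoxy-7-(triisopropylsilyloxy)-8-[(2S)-2-(tert-butyldimethylsilyloxy)-3-methylbut-3-enyl]flavone | C=C(C)[C@@H](O[Si](C)(C)C(C)(C)C)Cc1c(O[Si](C(C)C)(C(C)C)C(C)C)cc(O)c2c(=O)c(OCOC)c(-c3ccc(OC)cc3)oc12 | intermediate
26 | 3,5-dihydroxy-4'-methoxy-7-(triisopropylsilyloxy)-8-[(2S)-2-(tert-butyldimethylsilyloxy)-3-methylbut-3-enyl]flavone | C=C(C)[C@@H](O[Si](C)(C)C(C)(C)C)Cc1c(O[Si](C(C)C)(C(C)C)C(C)C)cc(O)c2c(=O)c(O)c(-c3ccc(OC)cc3)oc12 | intermediate
27 | 2''-hydroxy-3''-en-anhydroicaritin (3,5,7-trihydroxy-8-[(2S)-2-hydroxy-3-methylbut-3-enyl]-4'-methoxyflavone) | C=C(C)[C@@H](O)Cc1c(O)cc(O)c2c(=O)c(O)c(-c3ccc(OC)cc3)oc12 | target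

**Step count and risks**

Total step count: 15. Longest linear sequence: 10 steps (1–4, 9–11, 13–15 from kojic acid; equally 5–11, 13–15 from the lactone).

Steps most likely to fail:

1. Step 13. After loss of nitrogen, a hydrogen of the neighbouring CH2 may shift to the carbene carbon (enone formation) faster than the electron-poor pyranonyl group migrates, and the aryl-pyranone chromophore may take up the light in place of the diazo group. This particular diazo ketone has not been put through the reaction.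
   - The fallback sets out from aldehyde 6 and alkyne 20 and comes back at flavone 25. It takes the chain off the diazo carbon, so that no hydrogen can shift, and puts it on C8 after ring A exists.
   - Aldehyde 6 is oxidised (NaClO2, NaH2PO4, 2-methyl-2-butene, t-BuOH/H2O) to 5-(methoxymethoxy)-6-(4-methoxyphenyl)-4-oxo-4H-pyran-2-carboxylic acid F1.
   - Activation as the isobutyl carbonic anhydride F2 (i-BuOCOCl, N-methylmorpholine) and reaction with Me3SiCHN2 give 2-(diazoacetyl)-5-(methoxymethoxy)-6-(4-methoxyphenyl)-4H-pyran-4-one F3.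
   - Irradiation of F3 with 20 under the conditions of step 13 should give 5-hydroxy-3-(methoxymethoxy)-4'-methoxy-7-(triisopropylsilyloxy)flavone F4.
   - Mitsunobu O-prenylation of the 5-OH (3-methylbut-2-en-1-ol, PPh3, DIAD) gives the 5-O-prenyl ether F5.
   - Eu(fod)3-catalysed para-Claisen–Cope rearrangement (PhCl, 85 °C), the established way to 8-prenylflavonols of the icaritin type, carries the prenyl group through C6 to C8 and gives 8-prenylflavone F6.
   - Shi epoxidation (KHSO5, the fructose-derived ketone enantiomer that delivers the (2''S)-epoxide) gives the [(2S)-3,3-dimethyloxiran-2-yl]methyl flavone F7.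
   - Diethylaluminium 2,2,6,6-tetramethylpiperidide opens F7 by removal of a methyl hydrogen, with the C2''–O bond intact, to the (S)-allylic alcohol F8.
   - TBSCl/imidazole silylates the secondary alcohol (the chelated 5-OH does not react) and gives 25.

2. Step 9. The Grignard reagent may attack the pyranone ring (conjugate addition or addition to the C4 carbonyl, followed by ring opening) in competition with 1,2-addition to the aldehyde.
   - The fallback sets out from aldehyde 6 and Grignard reagent 12 and comes back at ketone 14. It makes the bond by palladium-catalysed acyl coupling of a soft organozinc reagent instead of polar carbonyl addition.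
   - The carboxylic acid F1 (Pinnick oxidation of 6, as in the first fallback) is converted with EtSH, EDC and DMAP into the S-ethyl thioester F9.
   - Grignard reagent 12 is transmetalated with ZnCl2 to the alkylzinc chloride F10.
   - Fukuyama coupling of F9 with F10 (PdCl2(PPh3)2, toluene/THF, rt) gives ketone 14 directly, which also removes the oxidation of step 10.

3. Step 7. The ylide or the alkoxide may enolise the α-siloxy ketone, which would erode the stereocentre, and the primary alkoxide may draw the silyl group over from the secondary oxygen.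
   - The fallback sets out from hydroxy ketone 9 and comes back at bromide 11. It changes the order so that neither an alkoxide nor a basic ylide meets the α-siloxy ketone.
   - Appel bromination of 9 (CBr4, PPh3, CH2Cl2) gives (3S)-5-bromo-3-(tert-butyldimethylsilyloxy)pentan-2-one F11.
   - Non-basic titanium methylenation (Zn, CH2Br2, TiCl4, Takai–Lombardo conditions) converts the ketone of F11 into the 1,1-disubstituted alkene, which is 11.

Further compounds
F1 | step 13 | 5-(methoxymethoxy)-6-(4-methoxyphenyl)-4-oxo-4H-pyran-2-carboxylic acid | OC(=O)c1cc(=O)c(OCOC)c(-c2ccc(OC)cc2)o1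
F2 | step 13 | isobutyl carbonic anhydride of 5-(methoxymethoxy)-6-(4-methoxyphenyl)-4-oxo-4H-pyran-2-carboxylic acid | CC(C)COC(=O)OC(=O)c1cc(=O)c(OCOC)c(-c2ccc(OC)cc2)o1
F3 | step 13 | 2-(diazoacetyl)-5-(methoxymethoxy)-6-(4-methoxyphenyl)-4H-pyran-4-one | [N-]=[N+]=CC(=O)c1cc(=O)c(OCOC)c(-c2ccc(OC)cc2)o1
F4 | step 13 | 5-hydroxy-3-(methoxymethoxy)-4'-methoxy-7-(triisopropylsilyloxy)flavone | COCOc1c(-c2ccc(OC)cc2)oc2cc(O[Si](C(C)C)(C(C)C)C(C)C)cc(O)c2c1=O
F5 | step 13 | 3-(methoxymethoxy)-4'-methoxy-5-(3-methylbut-2-enyloxy)-7-(triisopropylsilyloxy)flavone | COCOc1c(-c2ccc(OC)cc2)oc2cc(O[Si](C(C)C)(C(C)C)C(C)C)cc(OCC=C(C)C)c2c1=O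
F6 | step 13 | 5-hydroxy-3-(methoxymethoxy)-4'-methoxy-8-(3-methylbut-2-enyl)-7-(triisopropylsilyloxy)flavone | CC(C)=CCc1c(O[Si](C(C)C)(C(C)C)C(C)C)cc(O)c2c(=O)c(OCOC)c(-c3ccc(OC)cc3)oc12
F7 | step 13 | 8-{[(2S)-3,3-dimethyloxiran-2-yl]methyl}-5-hydroxy-3-(methoxymethoxy)-4'-methoxy-7-(triisopropylsilyloxy)flavone | CC1(C)O[C@H]1Cc1c(O[Si](C(C)C)(C(C)C)C(C)C)cc(O)c2c(=O)c(OCOC)c(-c3ccc(OC)cc3)oc12
F8 | step 13 | 5-hydroxy-8-[(2S)-2-hydroxy-3-methylbut-3-enyl]-3-(methoxymethoxy)-4'-methoxy-7-(triisopropylsilyloxy)flavone | C=C(C)[C@@H](O)Cc1c(O[Si](C(C)C)(C(C)C)C(C)C)cc(O)c2c(=O)c(OCOC)c(-c3ccc(OC)cc3)oc12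
F9 | step 9 | S-ethyl 5-(methoxymethoxy)-6-(4-methoxyphenyl)-4-oxo-4H-pyran-2-carbothioate | CCSC(=O)c1cc(=O)c(OCOC)c(-c2ccc(OC)cc2)o1
F10 | step 9 | [(3S)-3-(tert-butyldimethylsilyloxy)-4-methylpent-4-enyl]zinc chloride | C=C(C)[C@@H](O[Si](C)(C)C(C)(C)C)CC[Zn]Cl
F11 | step 7 | (3S)-5-bromo-3-(tert-butyldimethylsilyloxy)pentan-2-one | CC(=O)[C@@H](O[Si](C)(C)C(C)(C)C)CCBr
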